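All runs come from a simulation for an exercise, and the scatter is random.

The pitfall in the beta run was to read the excess at its start. At 0.200 min it comes to 100%, yet the scatter of the readings moves that figure by about 48 percentage points.

| setting | beta | flask |
|---|---|---|
| left-handed substrate | 0.50 M | 0.25 M |
| right-handed substrate | 0.50 M | 0.25 M |
| partner | 4 equiv | 4.00 equiv |
| remark | run made earlier |  |
| time |  | 25 min |

beta run (percent of the left-handed substrate and right-handed substrate together charged)

| time / min | left-handed product / % | right-handed product / % |
|---|---|---|
| 0.200 | 2.1 | 0 |
| 0.333 | 4.1 | 2.0 |
| 0.500 | 5.2 | 3.3 |
| 0.667 | 7.3 | 4.1 |
| 1.00 | 10.4 | 4.6 |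
| 1.50 | 13.6 | 7.0 |
| 2.50 | 20.0 | 10.7 |

(scatter of a reading: 0.5 percentage points)

- partner is single-handed; left-handed substrate and right-handed substrate are mirror images of each other, charged as a racemate, each of them at the stated concentration
- an excess is the difference of the two amounts in percent of their sum
- an excess is below zero if the other one leads
- the handed part of partner does not stay in what it makes, so the products of the two hands are mirror images too

1. left-handed product and right-handed product together, in percent of the left-handed substrate and right-handed substrate charged together, at 25 min
2. excess of left-handed product over right-handed product in the product at 25 min
3. whether the exchange between left-handed substrate and right-handed substrate keeps pace with the reaction: how far the product's excess at 25 min gets from its value without exchange to its value with instant exchange (above 80% keeps pace, below 20% hardly takes part, else lags behind)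

I wanted one thing that stays nearly constant early on: the ratio of left-handed to right-handed product, the selectivity factor. So I asked first what an error in each input would do to it. The beta run holds a single charge and stops at 2.50 min, far short of 25 min, so its readings do not tell what c(left-handed substrate) = 0.25 M or the longer time do to this ratio. The readings do matter: the error of the excess shrinks as the sum of the two products grows, so at 2.50 min the excess is good to about 2.3 points. That reading gave a ratio of 1.87. From it I reckoned the frozen excess, 30.3%, the excess the product holds if that ratio stays put, and I took it as my estimate for instant exchange, with the two substrates kept equal. I committed to this as the level against which the excess at 25 min measures the exchange.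

The forecast gave a yield of 82% and an excess of 14%, and said the exchange hardly takes part, since the slight fall of the excess and the declining rate “mildly favour little exchange”. Its excess lies 16 points below my frozen one.

The flask gave 67.6% and an excess of 22.1%, and the exchange lags behind, at 45% of the way. At 25.0 min, right-handed substrate led left-handed substrate by 11.4% among what was left. The product stood 8.2 points under the frozen excess.

    partner + left-handed substrate → left-handed product (k = 0.00200 M⁻¹ s⁻¹)
    partner → decomposed reagent (k = 5.00 × 10⁻⁴ s⁻¹)
    partner + right-handed substrate → right-handed product (k = 9.80 × 10⁻⁴ M⁻¹ s⁻¹)
    partner → decomposition product (k = 6.00 × 10⁻⁶ s⁻¹)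
    left-handed substrate ⇌ right-handed substrate (k = 8.20 × 10⁻⁴ s⁻¹)
    left-handed product ⇌ right-handed product (k = 6.90 × 10⁻⁵ s⁻¹)

In the neighbour flask with 1.00 equiv of partner, the frozen excess again says 30.3%. The computed excess there was 28.0% at a yield of 23.0%, closer to it than in the flask with 4.00 equiv.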